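The chair opened the meeting on amber and teal by tabling the charges, the readings and the questions, then asked whether the flat stretches of J could be read as final yields.

| flask | X | D | E | temperature | remark | time |
|---|---|---|---|---|---|---|
| south-west | 9 mM | 2 equiv | 3.6 mM | 37 °C | run made earlier |  |
| east | 14 mM | 2 equiv | 3.6 mM | 52 °C | run made earlier |  |
| west | 18 mM | 3 equiv | 3.6 mM | 37 °C | run made earlier |  |
| amber | 18 mM | 2.00 equiv | 3.60 mM | 48 °C |  | 6.0 min |
| teal | 18 mM | 2.00 equiv | 3.60 mM | 40 °C |  | 6.0 min |

| run | time / min | J / % |
|---|---|---|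
| south-west | 0.417 | 1 |
| south-west | 1.33 | 5 |
| south-west | 2.00 | 8 |
| south-west | 3.00 | 17 |
| south-west | 5.00 | 28 |
| south-west | 6.00 | 30 |
| east | 0.500 | 10 |
| east | 1.00 | 21 |
| east | 1.50 | 23 |
| east | 2.00 | 25 |
| east | 3.00 | 29 |
| west | 1.33 | 17 |
| west | 2.50 | 34 |
| west | 4.00 | 49 |
| west | 5.00 | 53 |
| west | 6.00 | 54 |

(scatter of a reading: 1.5 percentage points)

1. which of the two there is more of at the end, amber (J / Z)
2. which of the two there is more of at the end, teal (J / Z)
3. final J, as a percentage of the X charged, in amber
4. final J, as a percentage of the X charged, in teal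

The kineticist answered that the runs must first be put on a common clock. She proposed a pseudo-first-order treatment of X in D, with E as a small correction that takes D one for one. Net D is then N = [D]₀ − [E]₀, which is 50.4 mM in west and 32.4 mM in teal, less than in west.

Her west-equivalent time, t_w, is the reading time multiplied by N of the flask and divided by N of west. For teal this gives 3.86 min, and interpolating the west readings there gives J of 47.6%. That leaves 52.4% for X, Z and anything unseen, so she put J ahead in teal.

She conceded two weaknesses. Teal is hotter than west, and the rule misses south-west: its N of 14.4 mM gives 1.71 min, where the west interpolation reads 22.6% against the 30% measured. She offered no figure for amber, since the rule holds temperature fixed.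

The forecaster reported J of 34% in amber and 37% in teal, with Z ahead in amber and Z in teal. One of the views weighed was that “the plateau depends only on equivalents”. The two parties differed on teal.

The flasks gave J 33.6% and Z 53.3% in amber, J 47.1% and Z 29.9% in teal.

    D + E → G (k = 3.30 L mol⁻¹ s⁻¹, Ea = 61.0 kJ mol⁻¹)
    Q ⇌ J (K = 12.0, k = 0.0170 s⁻¹, Ea = 87.0 kJ mol⁻¹, ΔH = −88.0 kJ mol⁻¹)
    Q ⇌ Z (K = 260, k = 0.00820 s⁻¹, Ea = 83.0 kJ mol⁻¹, ΔH = 6.00 kJ mol⁻¹)
    X + D → Q + L (k = 0.220 L mol⁻¹ s⁻¹, Ea = 50.0 kJ mol⁻¹)
    (constants at 40 °C)

Amber and teal share a t_w of 3.86 min, which gave 47.6%, yet amber ends 13 percentage points below teal. With the difference in temperature taken away, amber gives 47.1%, so that difference accounts for the gap. With teal's charges held at 37 °C for 6.0 min, the same t_w, that flask gives J 45.5%.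

The numbers in the tables are simulated from invented constants; the scatter is artificial.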